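Locants (target): C1 isobutyryl bridgehead; C2 and C4 ketones beside C3; C5 geranyl bridgehead; C6H2–C7H–C8Me2 bridge from C5 to C1; C9 bridging ketone; C10H2–C11H bridge from C7 to C3; C12Me2–C13H(i-Pr)–C14H2 completing the cyclopentane C3–C11–C12–C13–C14.
Enabling feature: C12 is a quaternary gem-dimethyl carbon bonded to C13, and the isopropyl group on C13 is the saturated end of a prenyl group on C3; a tertiary C12 radical, freed by decarboxylation of a C12 carboxylic acid, therefore closes the cyclopentane onto that alkene.
Retrosynthetic cuts, in order: C12–C13 (radical 5-exo, last step); C1–C8 (acid-induced cage closure); C3–C14 (prenylation); the two C12 methyl groups; C3–C11 (Michael ring closure); C5–C6 and C5–geranyl (alkylations of brominated isobutyrylphloroglucinol).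
Forward: the aromatic core is brominated at C3 (placeholder), geranylated at C5 and dearomatized there by a lavandulol-derived arm; after debromination the seven-membered ring C3–C4–C5–C6–C7–C10–C11 closes, C12 is dimethylated, C3 is prenylated, the six-membered ring C1–C9–C5–C6–C7–C8 closes to give the homoadamantane, and the cyclopentane closes last.
Stereochemistry: C7 comes from (S)-lavandulol; C5 from separation of the epimer pair formed at the dearomatization; C11 from substrate control in the Michael closure; C3 and C1 are dictated by the bridged ring system; C13 is set in the radical cyclization.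

Key step: step 14

Assumption: (S)-lavandulol of high enantiomeric purity is taken as available from the commercial racemate by lipase-mediated kinetic resolution; enolized polyketones are written as one tautomer throughout.

Step 1
Reactants: 1 (S)-lavandulol
Product: 2 (S)-lavandulyl tert-butyldiphenylsilyl ether
Conditions: t-BuPh2SiCl, imidazole, DMF, 23 °C
Reagents that add atoms: tert-butyl(chloro)diphenylsilane CC(C)(C)[Si](Cl)(c1ccccc1)c1ccccc1
Why: Imidazole-promoted silylation of the primary alcohol (silyl ether protection) masks the hydroxyl against the peracid and the ylide that follow and does not touch the C7 stereocentre.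

Step 2
Reactants: 2 (S)-lavandulyl tert-butyldiphenylsilyl ether
Product: 4 (3S)-3-{[tert-butyl(diphenyl)silyl]oxymethyl}-4-methylpent-4-enal, via epoxide 3 (not isolated)
Conditions: m-CPBA (1.05 equiv), NaHCO3, CH2Cl2, −20 °C; then H5IO6, THF/H2O, 0 °C
Reagents that add atoms: m-chloroperoxybenzoic acid OOC(=O)c1cccc(Cl)c1
Why: Prilezhaev epoxidation is markedly faster at the trisubstituted than at the 1,1-disubstituted alkene, and periodic acid then cleaves the epoxide oxidatively to the C11 aldehyde and acetone, while C7, being β to the aldehyde, cannot epimerize.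

Step 3
Reactants: 4 silyl-protected aldehyde
Product: 5 tert-butyl (2E,5S)-5-{[tert-butyl(diphenyl)silyl]oxymethyl}-6-methylhepta-2,6-dienoate
Conditions: Ph3P=CHCO2t-Bu, CH2Cl2, 23 °C
Reagents that add atoms: tert-butyl (triphenylphosphoranylidene)acetate CC(C)(C)OC(=O)C=P(c1ccccc1)(c1ccccc1)c1ccccc1
Why: Wittig olefination with a stabilized ylide should give the (E)-enoate that later acts as the Michael acceptor at C11, and the tert-butyl ester is chosen because it tolerates amide bases and is lost in formic acid.

Step 4
Reactants: 5 silyl-protected enoate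
Product: 6 tert-butyl (2E,5S)-5-(hydroxymethyl)-6-methylhepta-2,6-dienoate
Conditions: Bu4NF, AcOH (1:1), THF, 23 °C
Reagents that add atoms: none
Why: Fluoride-induced desilylation, buffered with acetic acid so that no alkoxide is present to add 5-exo to the enoate (oxa-Michael), frees the primary alcohol that becomes C6.

Step 5
Reactants: 7 isobutyrylphloroglucinol
Product: 8 1-(3-bromo-2,4,6-trihydroxyphenyl)-2-methylpropan-1-one
Conditions: NBS (1.0 equiv), THF, −78 → 0 °C
Reagents that add atoms: N-bromosuccinimide O=C1CCC(=O)N1Br
Why: Electrophilic aromatic bromination of the very electron-rich ring needs no catalyst, the two free positions are equivalent and the first bromine slows the second, so one equivalent at low temperature should give the monobromide whose bromine blocks C3 until step 8.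

Step 6
Reactants: 8 bromo-isobutyrylphloroglucinol; 9 geranyl bromide
Product: 10 1-{3-bromo-5-[(2E)-3,7-dimethylocta-2,6-dien-1-yl]-2,4,6-trihydroxyphenyl}-2-methylpropan-1-one
Conditions: NaOMe (1.05 equiv), MeOH, 0 → 23 °C
Reagents that add atoms: none
Why: Phenolate C-alkylation with an allylic bromide in a protic solvent favours carbon over oxygen, and since C5 is the only ring carbon that still bears hydrogen the site of geranylation is not in doubt.

Step 7
Reactants: 10 bromo-geranyl-isobutyrylphloroglucinol; 6 arm alcohol
Product: 12 (5R)-C5-alkylated bromo dienone, via triflate 11 (not isolated)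
Conditions: 6, (CF3SO2)2O, 2,6-lutidine, CH2Cl2, −78 °C; then 10, LiN(SiMe3)2 (2.1 equiv), THF, −78 → −30 °C; chromatographic separation of the C5 epimers
Reagents that add atoms: none
Why: Alkylative dearomatization of the lithium phenolate by the primary triflate (C-alkylation of an acylphloroglucinol) should go to C5, the only ring carbon free of bromine and acyl, and because the C7 centre is too remote to bias the two faces of the ring both C5 epimers are expected, of which the 5R epimer, the one whose arm later places the isopropenyl group over C1, is separated and carried on.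

Step 8
Reactants: 12 (5R)-bromo dienone
Product: 13 (5R)-debrominated dienone with C3–H
Conditions: Zn, AcOH, THF, 0 °C
Reagents that add atoms: none
Why: Zinc reduces the C–Br bond of the 2-bromo-1,3-dione (reductive dehalogenation through the zinc enolate, protonated by acetic acid) far faster than any alkene or the enoate, which unveils C3–H for the ring closure.

Step 9
Reactants: 13 debrominated dienone
Product: 14 bridged bicyclic Michael adduct (C3–C11 bond)
Conditions: DBU (0.3 equiv), MeCN, 40 °C
Reagents that add atoms: none
Why: Intramolecular Michael addition (7-exo-trig) of the enolized cyclic 1,3-dione through C3, its most nucleophilic carbon (C1 carries the acyl group and oxygen adducts revert), is drained by re-enolization of the adduct toward C2, and C11 is set under substrate control because the enoate can reach C3 only from the face of the C5 arm and turns its ester-bearing carbon toward the open C2 flank, away from the C5–C6 tether, which is the configuration of the target.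

Step 10
Reactants: 14 bicyclic Michael adduct
Product: 16 C12 gem-dimethyl ester, via monomethyl ester 15 (not isolated)
Conditions: LiN(i-Pr)2 (3.3 equiv), THF/DMPU, −78 °C, then MeI (1.1 equiv); LiN(i-Pr)2 (1.2 equiv), then MeI (1.5 equiv), −78 → −40 °C
Reagents that add atoms: iodomethane CI
Why: Ester enolate C-methylation carried out twice on the polyanion: the two enolized polyketone units are deprotonated first and are thereby protected, the ester enolate is the most basic and most reactive site, and retro-Michael loss of C3 is impossible as long as C3 is itself an enolate carbon, which is why the methyl groups are introduced before C3 is made quaternary; C11 is not affected and the transient C12 centre vanishes in the second methylation.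

Step 11
Reactants: 16 gem-dimethyl ester
Product: 17 C3-prenylated bicyclic trione
Conditions: Pd(PPh3)4 (5 mol%), methyl prenyl carbonate (1.1 equiv), THF, 23 °C
Reagents that add atoms: methyl 3-methylbut-2-en-1-yl carbonate COC(=O)OCC=C(C)C
Why: Tsuji–Trost allylation in which the soft dione enolate attacks the unsubstituted terminus of the π-prenylpalladium complex through carbon (O-allyl products re-ionize), at C3 rather than at the acyl-bearing C1, and only from the face opposite the C6–C7–C10 bridge, so that the configuration of the new quaternary C3 centre is fixed by the ring system.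

Step 12
Reactants: 17 C3-prenylated bicyclic trione
Product: 19 homoadamantane C12 carboxylic acid, via cage tert-butyl ester 18 (not isolated)
Conditions: HCO2H (neat), 23 °C
Reagents that add atoms: none
Why: Acid-induced cation–enol cyclization of the kind used for biomimetic closure of the bicyclo[3.3.1]nonane core: Markovnikov protonation of the isopropenyl group gives the tertiary C8 cation, which the C7 centre holds over C1, the only ring carbon still enolized now that C3 and C5 are quaternary, so that C–C bond formation closes ring C1–C9–C5–C6–C7–C8 and with it the cage, the C1 configuration being dictated by geometry, while ethers from O-capture re-ionize and the same acid cleaves the tert-butyl ester.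

Step 13
Reactants: 19 homoadamantane C12 carboxylic acid; 20 N-hydroxyphthalimide
Product: 21 N-(acyloxy)phthalimide of the C12 acid
Conditions: i-PrN=C=N-i-Pr, DMAP (0.1 equiv), CH2Cl2, 23 °C
Reagents that add atoms: none
Why: Carbodiimide esterification (Steglich type) of the hindered tertiary acid with N-hydroxyphthalimide meets no competing nucleophile, since the cage has no enolizable position and no free hydroxyl group.

Step 14
Reactants: 21 N-(acyloxy)phthalimide of the C12 acid
Product: 22 target CNP0379246.1
Conditions: Ru(bpy)3(PF6)2 (1 mol%), Hantzsch ester [diethyl 2,6-dimethyl-1,4-dihydropyridine-3,5-dicarboxylate] (1.5 equiv), CH2Cl2, 450 nm LED, 23 °C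
Reagents that add atoms: none
Why: The photoexcited ruthenium complex is reduced by the Hantzsch ester and passes one electron to the phthalimide ester, which fragments to phthalimide anion, CO2 and the tertiary C12 radical. This is the known reductive decarboxylative radical cyclization of N-(acyloxy)phthalimides onto alkenes with hydrogen-atom termination. The radical adds 5-exo-trig to C13 of the C3 prenyl group, closing the cyclopentane C3–C11–C12–C13–C14 and leaving a tertiary 2-propyl radical that takes a hydrogen atom from the Hantzsch ester to become the isopropyl group. C13 is set in a chair-like transition state in which the forming 2-propyl terminus lies pseudo-equatorial on the face of the new ring turned away from the C2 carbonyl and the C10 bridge, cis to H11, as in the target. The step needs cyclization to outrun direct reduction of the C12 radical and 5-exo to beat 6-endo attack; the gem-dimethyl group on C12, the fixed cis arrangement of C12 and C14 across the C11–C3 bond and the formation of a tertiary radical secure both, helped by the low concentration of hydrogen donor at any moment. The geranyl alkenes are out of reach of the radical and the ketones are not reduced under these conditions.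

Compound list
1 | (S)-lavandulol, (2S)-5-methyl-2-(prop-1-en-2-yl)hex-4-en-1-ol | OC[C@H](C(C)=C)CC=C(C)C | starting material
2 | tert-butyl{[(2S)-5-methyl-2-(prop-1-en-2-yl)hex-4-en-1-yl]oxy}diphenylsilane | CC(C)(C)[Si](c1ccccc1)(c1ccccc1)OC[C@H](C(C)=C)CC=C(C)C | intermediate
3 | tert-butyl{[(2S)-2-[(3,3-dimethyloxiran-2-yl)methyl]-3-methylbut-3-en-1-yl]oxy}diphenylsilane (both epoxide epimers) | CC(C)(C)[Si](c1ccccc1)(c1ccccc1)OC[C@H](C(C)=C)CC1OC1(C)C | intermediate
4 | (3S)-3-{[tert-butyl(diphenyl)silyl]oxymethyl}-4-methylpent-4-enal | CC(C)(C)[Si](c1ccccc1)(c1ccccc1)OC[C@H](C(C)=C)CC=O | intermediate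
5 | tert-butyl (2E,5S)-5-{[tert-butyl(diphenyl)silyl]oxymethyl}-6-methylhepta-2,6-dienoate | CC(C)(C)[Si](c1ccccc1)(c1ccccc1)OC[C@H](C(C)=C)C/C=C/C(=O)OC(C)(C)C | intermediate
6 | tert-butyl (2E,5S)-5-(hydroxymethyl)-6-methylhepta-2,6-dienoate | OC[C@H](C(C)=C)C/C=C/C(=O)OC(C)(C)C | intermediate
7 | isobutyrylphloroglucinol, 2-methyl-1-(2,4,6-trihydroxyphenyl)propan-1-one | CC(C)C(=O)c1c(O)cc(O)cc1O | starting material
8 | 1-(3-bromo-2,4,6-trihydroxyphenyl)-2-methylpropan-1-one | CC(C)C(=O)c1c(O)cc(O)c(Br)c1O | intermediate
9 | geranyl bromide, (2E)-1-bromo-3,7-dimethylocta-2,6-diene | CC(C)=CCC/C(C)=C/CBr | starting material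
10 | 1-{3-bromo-5-[(2E)-3,7-dimethylocta-2,6-dien-1-yl]-2,4,6-trihydroxyphenyl}-2-methylpropan-1-one | CC(C)=CCC/C(C)=C/Cc1c(O)c(Br)c(O)c(C(=O)C(C)C)c1O | intermediate
11 | tert-butyl (2E,5S)-6-methyl-5-{[(trifluoromethanesulfonyl)oxy]methyl}hepta-2,6-dienoate | FC(F)(F)S(=O)(=O)OC[C@H](C(C)=C)C/C=C/C(=O)OC(C)(C)C | intermediate
12 | tert-butyl (2E,5R)-5-({(1R)-3-bromo-1-[(2E)-3,7-dimethylocta-2,6-dien-1-yl]-2,4-dihydroxy-5-(2-methylpropanoyl)-6-oxocyclohexa-2,4-dien-1-yl}methyl)-6-methylhepta-2,6-dienoate (ring C1 is C5 of the target; the arm centre keeps the lavandulol geometry, its descriptor changes with the priorities) | CC(C)=CCC/C(C)=C/C[C@@]1(C[C@H](C(C)=C)C/C=C/C(=O)OC(C)(C)C)C(O)=C(Br)C(O)=C(C(=O)C(C)C)C1=O | intermediate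
13 | tert-butyl (2E,5R)-5-({(1R)-1-[(2E)-3,7-dimethylocta-2,6-dien-1-yl]-2,4-dihydroxy-5-(2-methylpropanoyl)-6-oxocyclohexa-2,4-dien-1-yl}methyl)-6-methylhepta-2,6-dienoate | CC(C)=CCC/C(C)=C/C[C@@]1(C[C@H](C(C)=C)C/C=C/C(=O)OC(C)(C)C)C(O)=CC(O)=C(C(=O)C(C)C)C1=O | intermediate
14 | bridged bicyclo[4.3.1]decane Michael adduct (target locants): C11 bonded to C3 and carrying CH2CO2t-Bu; geranyl on C5; isopropenyl on C7; isobutyryl on C1; C4 ketone; enols C2(OH)=C3 and C9(OH)=C1; C5, C7 and C11 configured as in the target | CC(C)=CCC/C(C)=C/C[C@@]12C[C@H](C(C)=C)C[C@H](CC(=O)OC(C)(C)C)C(C1=O)=C(O)C(C(=O)C(C)C)=C2O | intermediate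
15 | monomethyl ester: 14 with C12H(CH3)CO2t-Bu on C11 (both C12 epimers) | CC(C)=CCC/C(C)=C/C[C@@]12C[C@H](C(C)=C)C[C@H](C(C)C(=O)OC(C)(C)C)C(C1=O)=C(O)C(C(=O)C(C)C)=C2O | intermediate
16 | gem-dimethyl ester: 14 with C12(CH3)2CO2t-Bu on C11 | CC(C)=CCC/C(C)=C/C[C@@]12C[C@H](C(C)=C)C[C@H](C(C)(C)C(=O)OC(C)(C)C)C(C1=O)=C(O)C(C(=O)C(C)C)=C2O | intermediate
17 | C3-prenylated bicyclic trione: 16 with quaternary C3 bearing prenyl (on the face opposite the C6–C7–C10 bridge); C2 and C4 ketones; enol C9(OH)=C1 | CC(C)=CCC/C(C)=C/C[C@@]12C[C@H](C(C)=C)C[C@H](C(C)(C)C(=O)OC(C)(C)C)[C@@](CC=C(C)C)(C1=O)C(=O)C(C(=O)C(C)C)=C2O | intermediate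
18 | homoadamantane-2,4,9-trione tert-butyl ester (target locants): C1 isobutyryl, C3 prenyl, C5 geranyl, C8 gem-dimethyl, C11 carrying C(CH3)2CO2t-Bu; all centres as in the target | CC(C)=CCC/C(C)=C/C[C@@]12C[C@H]3C[C@H](C(C)(C)C(=O)OC(C)(C)C)[C@@](CC=C(C)C)(C1=O)C(=O)[C@@](C(=O)C(C)C)(C2=O)C3(C)C | intermediate
19 | homoadamantane C12 carboxylic acid: 18 with C(CH3)2CO2H on C11 | CC(C)=CCC/C(C)=C/C[C@@]12C[C@H]3C[C@H](C(C)(C)C(=O)O)[C@@](CC=C(C)C)(C1=O)C(=O)[C@@](C(=O)C(C)C)(C2=O)C3(C)C | intermediate
20 | N-hydroxyphthalimide | O=C1c2ccccc2C(=O)N1O | starting material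
21 | N-(acyloxy)phthalimide of acid 19 (precursor of the key step) | CC(C)=CCC/C(C)=C/C[C@@]12C[C@H]3C[C@H](C(C)(C)C(=O)ON5C(=O)c6ccccc6C5=O)[C@@](CC=C(C)C)(C1=O)C(=O)[C@@](C(=O)C(C)C)(C2=O)C3(C)C | intermediate
22 | CNP0379246.1: homoadamantane trione with the fused cyclopentane C3–C11–C12–C13–C14, isopropyl on C13, geranyl on C5, isobutyryl on C1 | CC(C)=CCC/C(C)=C/C[C@@]12C[C@H]3C[C@@H]4C(C)(C)[C@@H](C(C)C)C[C@]4(C1=O)C(=O)[C@@](C(=O)C(C)C)(C2=O)C3(C)C | target

Total step count: 14. Longest linear sequence: 12 steps (steps 1–4 and 7–14, from (S)-lavandulol); the aromatic branch (steps 5 and 6) joins at step 7.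

Steps most likely to fail

Step 9 (Michael ring closure). The seven-membered ring may close slowly, so that reversible O-cyclization, attack through the acyl-bearing C1 or approach from the other face of C11 take over. The fallback sets out from 13 and comes back at 14. The dienol is silylated (Me3SiCl, Et3N, CH2Cl2) to the bis(trimethylsilyl) dienol ether of 13 F1. The ring is then closed as an intramolecular Mukaiyama–Michael reaction (TiCl4, CH2Cl2, −78 °C, aqueous work-up). Here the Lewis acid activates the enoate instead of a base activating the donor, and only C3, the carbon terminus of the silyl dienol ether, can add. Loss of the silyl groups on work-up gives 14.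

Step 11 (C3 prenylation). Shielding of C3 by the neighbouring quaternary C12 may divert the allyl unit to oxygen or to C1. The fallback sets out from 16 and comes back at 17. The dianion is O-allylated at the C2 enol oxygen (allyl bromide, K2CO3, acetone) to the O2-allyl enol ether of 16 F2. Claisen rearrangement (toluene, 110 °C) then delivers the allyl group intramolecularly to C3, the carbon terminus of the enol double bond, giving the C3-allyl analogue of 17 F3. Cross-metathesis with 2-methyl-2-butene ((H2IMes)(PCy3)Cl2Ru=CHPh, the second-generation Grubbs catalyst, CH2Cl2, 40 °C) turns allyl into prenyl and returns 17.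

Step 12 (acid cage closure). Protonation of the geranyl or prenyl alkenes may start cation–olefin cyclization or ether formation, the C8 cation may be held by enol oxygen, or C7 may lose its configuration by elimination and reprotonation. The fallback sets out from 17 and comes back at 19. Iodonium-induced carbocyclization under buffered conditions (I2, KI, KHCO3, THF/H2O, 0 °C) lets the enolate carbon C1 open the iodonium ion of the isopropenyl group at its internal carbon C8, giving the iodomethyl cage tert-butyl ester F4. Radical deiodination (Bu3SnH, AIBN, toluene, 80 °C) converts CH2I into the second C8 methyl group and gives 18, which is then isolated. Its tert-butyl ester is removed without protic acid (Me3SiOSO2CF3, 2,6-lutidine, CH2Cl2, 0 °C, then water) to reach 19.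

Further compounds
F1 | step 9 | bis(trimethylsilyl) dienol ether of 13 (silylated at the C2 and C4 oxygens) | CC(C)=CCC/C(C)=C/C[C@@]1(C[C@H](C(C)=C)C/C=C/C(=O)OC(C)(C)C)C(O[Si](C)(C)C)=CC(O[Si](C)(C)C)=C(C(=O)C(C)C)C1=O
F2 | step 11 | O2-allyl enol ether of 16 | CC(C)=CCC/C(C)=C/C[C@@]12C[C@H](C(C)=C)C[C@H](C(C)(C)C(=O)OC(C)(C)C)C(C1=O)=C(OCC=C)C(C(=O)C(C)C)=C2O
F3 | step 11 | C3-allyl analogue of 17 | CC(C)=CCC/C(C)=C/C[C@@]12C[C@H](C(C)=C)C[C@H](C(C)(C)C(=O)OC(C)(C)C)[C@@](CC=C)(C1=O)C(=O)C(C(=O)C(C)C)=C2O
F4 | step 12 | iodomethyl cage tert-butyl ester (18 with CH2I in place of one C8 methyl group, both C8 epimers) | CC(C)=CCC/C(C)=C/C[C@@]12C[C@H]3C[C@H](C(C)(C)C(=O)OC(C)(C)C)[C@@](CC=C(C)C)(C1=O)C(=O)[C@@](C(=O)C(C)C)(C2=O)C3(C)CI
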